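**Retrosynthetic overview**
1. Target ⇐ hydroxy enone acid: the ether bridge of ring A closes last by intramolecular oxa-Michael addition; the acrylic acid comes from a methyl ketone (enol triflate, CO insertion).
2. Ring C (cyclohexane) ⇐ unsaturated spiro-δ-lactone + racemic four-carbon iodide: copper-catalysed 1,4-addition, then intramolecular lactone-enolate alkylation (cis fusion); the side-chain centre is set afterwards by equilibration.
3. Ring B (spiro-lactone) ⇐ key intermolecular Michael addition of a 2-formyl cyclohexenone to methyl acrylate (creates the quaternary spiro carbon), then aldehyde reduction and lactonisation.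
4. Ring A ⇐ aldol condensation of a keto aldehyde whose single stereocentre comes from an Evans alkylation; formyl group by Claisen condensation with ethyl formate.
5. Ring order: A (carbocycle) → B (lactone) → C (cyclohexane) → ether bridge.

Assumption: racemic 27 is used on purpose, so compounds 29–36 are pairs of epimers at the dioxolane- or acetyl-bearing carbon (left open in their SMILES) until step 25 converges them.

**Route**

Step 1
Reactants: 1 3,3-dimethylpent-4-enoic acid; 2 (S)-4-benzyloxazolidin-2-one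
Product: 4 N-(3,3-dimethylpent-4-enoyl) oxazolidinone, via mixed pivalic anhydride 3 (not isolated)
Conditions: PivCl, Et3N, THF, −20 °C; then 2, LiCl, −20 °C → rt
Reagents that add atoms: none
Why: N-acylation of the oxazolidinone through the mixed anhydride attaches the chiral auxiliary; no stereocentre is formed.

Step 2
Reactants: 4 N-acyl oxazolidinone; 5 3-bromo-2-methylprop-1-ene
Product: 6 (2S)-alkylated imide
Conditions: NaN(SiMe3)2, THF, −78 °C; then 5, −78 → −40 °C
Reagents that add atoms: none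
Why: Evans asymmetric alkylation: the chelated Z-enolate is attacked by the allylic bromide on the face opposite the benzyl group, which sets the (S) centre that later carries the CH2O bridge arm.

Step 3
Reactants: 6 (2S)-alkylated imide
Product: 7 (2S)-dienyl alcohol
Conditions: LiBH4, MeOH (1 equiv), Et2O, 0 °C
Reagents that add atoms: none
Why: Reductive cleavage of the N-acyl oxazolidinone by hydride gives the primary alcohol and returns the auxiliary without touching the stereocentre or the alkenes.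

Step 4
Reactants: 7 (2S)-dienyl alcohol
Product: 8 TBDPS ether
Conditions: TBDPSCl, imidazole, CH2Cl2, rt
Reagents that add atoms: tert-butyl(chloro)diphenylsilane, CC(C)(C)[Si](Cl)(c1ccccc1)c1ccccc1
Why: Silyl ether protection of the primary alcohol with a group that survives base, hydrogenation, organometallics and buffered HF.

Step 5
Reactants: 8 TBDPS ether
Product: 9 (3S)-keto aldehyde
Conditions: OsO4 (2 mol %), NaIO4, 2,6-lutidine, dioxane/H2O (3:1), rt
Reagents that add atoms: sodium periodate, [Na+].[O-]I(=O)(=O)=O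
Why: Lemieux–Johnson oxidative cleavage of both terminal alkenes gives the 1,5-keto aldehyde; the aldehyde has no α-hydrogen and the stereocentre is not enolisable.

Step 6
Reactants: 9 (3S)-keto aldehyde
Product: 11 ring A enone, via β-hydroxy ketone 10 (not isolated)
Conditions: pyrrolidine (0.3 equiv), AcOH (0.3 equiv), PhMe, 70 °C
Reagents that add atoms: none
Why: Intramolecular aldol condensation: only the methyl group can reach the aldehyde through a six-membered transition state, and dehydration gives the cyclohexenone.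

Step 7
Reactants: 11 ring A enone; 12 ethyl formate
Product: 13 6-hydroxymethylidene enone
Conditions: NaH, EtOH (cat.), THF, 0 °C → rt; then 1 M HCl
Reagents that add atoms: none
Why: Crossed Claisen condensation with ethyl formate is regiospecific because C-6 is the only enolisable position (C-4 is quaternary).

Step 8 (key step)
Reactants: 13 6-hydroxymethylidene enone; 14 methyl acrylate
Product: 15 formyl enone ester (Michael adduct)
Conditions: 14 (3 equiv), DBU (0.2 equiv), MeCN, 0 °C → rt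
Reagents that add atoms: none
Why: Intermolecular Michael addition of the stabilised formyl-enone anion to methyl acrylate: the acceptor approaches the planar donor carbon anti to the neighbouring CH2OTBDPS group, creating the quaternary (future spiro) centre with the propanoate chain trans to that group.

Step 9
Reactants: 15 formyl enone ester
Product: 16 saturated formyl keto ester
Conditions: H2 (1 atm), 10% Pd/C, EtOAc, rt
Reagents that add atoms: none
Why: Catalytic hydrogenation saturates the disubstituted enone C=C (aldehyde, ketone and ester untouched), removing an acceptor that would intercept later enolates and the copper reagent.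

Step 10
Reactants: 16 saturated formyl keto ester
Product: 18 spiro keto lactone, via hydroxy ester 17 (not isolated)
Conditions: NaBH4, MeOH/CH2Cl2 (1:4), −78 °C; aq. NH4Cl; then TsOH·H2O (cat.), PhMe, 60 °C
Reagents that add atoms: none
Why: Chemoselective hydride reduction of the aldehyde (far more reactive than the α-quaternary ketone or the ester) followed by acid-catalysed lactonisation of the δ-hydroxy ester.

Step 11
Reactants: 18 spiro keto lactone
Product: 19 α-phenylselanyl lactone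
Conditions: LiN(iPr)2 (2.3 equiv), THF, −78 °C; PhSeSePh (1.05 equiv), HMPA, −78 °C; aq. NH4Cl
Reagents that add atoms: diphenyl diselenide, c1ccc(cc1)[Se][Se]c1ccccc1
Why: α-Selenenylation of the ketone/lactone dienolate: the more basic lactone enolate reacts with the diselenide, which does not selenenylate ketone enolates productively.

Step 12
Reactants: 19 α-phenylselanyl lactone
Product: 21 unsaturated spiro lactone, via selenoxide 20 (not isolated)
Conditions: 30% H2O2, pyridine, CH2Cl2, 0 °C → rt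
Reagents that add atoms: none
Why: Selenoxide syn-elimination toward the only β-hydrogens gives the endocyclic α,β-unsaturated δ-lactone.

Step 13
Reactants: 22 2-acetylbutyrolactone
Product: 23 dioxolane lactone
Conditions: HOCH2CH2OH, TsOH·H2O (cat.), PhMe, reflux (Dean–Stark)
Reagents that add atoms: ethylene glycol, OCCO
Why: Acid-catalysed ketalisation protects the ketone of the β-keto lactone.

Step 14
Reactants: 23 dioxolane lactone
Product: 24 dioxolane diol
Conditions: LiAlH4, THF, 0 °C → rt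
Reagents that add atoms: none
Why: Hydride reduction of the lactone gives the 1,4-diol.

Step 15
Reactants: 24 dioxolane diol
Product: 25 monotosylate
Conditions: TsCl (1.05 equiv), pyridine, CH2Cl2, −20 °C
Reagents that add atoms: 4-methylbenzenesulfonyl chloride, Cc1ccc(cc1)S(=O)(=O)Cl
Why: Selective sulfonylation of the unhindered primary alcohol; the other hydroxyl is β-branched next to a quaternary carbon.

Step 16
Reactants: 25 monotosylate
Product: 26 TBS ether tosylate
Conditions: TBSOTf, 2,6-lutidine, CH2Cl2, −78 °C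
Reagents that add atoms: tert-butyldimethylsilyl triflate, CC(C)(C)[Si](C)(C)OS(=O)(=O)C(F)(F)F
Why: Silylation of the hindered alcohol with the reactive silyl triflate at low temperature outpaces tetrahydrofuran formation.

Step 17
Reactants: 26 TBS ether tosylate
Product: 27 racemic iodide
Conditions: NaI, NaHCO3, acetone, 50 °C
Reagents that add atoms: sodium iodide, [Na+].[I-]
Why: Finkelstein SN2 displacement of the primary tosylate by iodide.

Step 18
Reactants: 21 unsaturated spiro lactone; 27 racemic iodide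
Product: 30 1,4-adduct (5R; side-chain epimers), via Grignard reagent 28 (not isolated), via silyl ketene acetal 29 (not isolated)
Conditions: 27, Mg, Et2O, rt; then added to 21, CuBr·SMe2 (10 mol %), Me3SiCl, HMPA, THF, −78 °C; aq. NH4Cl
Reagents that add atoms: none
Why: Copper-catalysed, Me3SiCl-accelerated conjugate addition of the Grignard reagent: attack on the β-carbon comes from the face flanked by the flat ketone carbonyl, anti to the ring carbon bearing CH2OTBDPS, setting the (R) centre; work-up hydrolyses the silyl ketene acetal.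

Step 19
Reactants: 30 1,4-adduct
Product: 31 primary alcohol
Conditions: HF·pyridine, pyridine, THF, 0 °C
Reagents that add atoms: none
Why: Selective desilylation: buffered HF cleaves the primary TBS ether and leaves the TBDPS ether and the dioxolane.

Step 20
Reactants: 31 primary alcohol
Product: 32 primary iodide
Conditions: I2, PPh3, imidazole, CH2Cl2, 0 °C → rt
Reagents that add atoms: iodine, II
Why: Appel-type iodination converts the primary alcohol into the iodide by SN2.

Step 21
Reactants: 32 primary iodide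
Product: 33 TBS enol ether iodide
Conditions: TBSOTf, Et3N, CH2Cl2, −78 → −20 °C
Reagents that add atoms: tert-butyldimethylsilyl triflate, CC(C)(C)[Si](C)(C)OS(=O)(=O)C(F)(F)F
Why: Silyl enol ether formation at the only α-CH2 of the ketone masks it for the next step and prepares the later dehydrogenation; the lactone does not react.

Step 22
Reactants: 33 TBS enol ether iodide
Product: 34 cis-fused tricyclic silyl enol ether
Conditions: KN(SiMe3)2 (1.2 equiv), THF, −78 → −20 °C; aq. NH4Cl
Reagents that add atoms: none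
Why: Intramolecular 6-exo-tet alkylation of the lactone enolate: the tether delivers the electrophile to its own face, giving the cis ring fusion under kinetic control (as in Piers-type annulations).

Step 23
Reactants: 34 cis-fused tricyclic silyl enol ether
Product: 35 tricyclic enone (dioxolane)
Conditions: Pd(OAc)2 (1.1 equiv), MeCN, 40 °C
Reagents that add atoms: none
Why: Saegusa–Ito oxidation of the silyl enol ether regenerates the ring A enone; over-oxidation is impossible because the γ-carbon is quaternary.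

Step 24
Reactants: 35 tricyclic enone (dioxolane)
Product: 36 methyl ketone (C-7' epimers)
Conditions: PPTS, acetone/H2O (9:1), 55 °C
Reagents that add atoms: water, O
Why: Acid-catalysed acetal hydrolysis liberates the methyl ketone.

Step 25
Reactants: 36 methyl ketone (C-7' epimers)
Product: 37 methyl ketone (7'R)
Conditions: DBU (0.2 equiv), PhMe, 50 °C
Reagents that add atoms: none
Why: Base-mediated epimerisation α to the methyl ketone: thermodynamic control places the acetyl group equatorial, away from the axial lactone carbonyl (1,3-diaxial clash), which is the configuration of the target.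

Step 26
Reactants: 37 methyl ketone (7'R)
Product: 38 enol triflate
Conditions: KN(SiMe3)2 (1.1 equiv), THF, −78 °C; PhNTf2, −78 → 0 °C; aq. NH4Cl
Reagents that add atoms: N-phenylbis(trifluoromethanesulfonimide), O=S(=O)(N(c1ccccc1)S(=O)(=O)C(F)(F)F)C(F)(F)F
Why: Kinetic deprotonation of the methyl group (the enone is not enolisable and the lactone α-CH is far less acidic) and O-triflation give the terminal enol triflate.

Step 27
Reactants: 38 enol triflate
Product: 39 2-(trimethylsilyl)ethyl acrylate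
Conditions: Pd(OAc)2 (10 mol %), Ph2P(CH2)3PPh2 (12 mol %), CO (1 atm), Me3SiCH2CH2OH, Et3N, DMF, 60 °C
Reagents that add atoms: carbon monoxide, [C-]#[O+]; 2-(trimethylsilyl)ethanol, C[Si](C)(C)CCO
Why: Palladium-catalysed alkoxycarbonylation (oxidative addition to zerovalent palladium, CO insertion, alcoholysis) installs the α-substituted acrylate.

Step 28
Reactants: 39 2-(trimethylsilyl)ethyl acrylate
Product: 41 target acid CNP0268721.2, via hydroxy enone acid 40 (not isolated)
Conditions: Bu4NF (4 equiv), THF, 0 °C → rt; then 1 M HCl to pH 3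
Reagents that add atoms: none
Why: Fluoride cleaves the TBDPS ether and the silylethyl ester, and the freed alkoxide closes the ether bridge by intramolecular oxa-Michael addition to the enone; the new C–O centre is dictated by the bridge, which can only form cis to the CH2O arm.

**Compound list**
Names of 34–40 use spiro[cyclohexane-1,4'-isochromane] numbering: C-1 is the spiro atom, C-2 the ring A carbonyl (or enol) carbon, C-6 the carbon bearing CH2O; C-1' is the lactone carbonyl, C-4a'/C-8a' the ring fusion, C-7' the carbon bearing the side chain.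

1 | 3,3-dimethylpent-4-enoic acid | C=CC(C)(C)CC(=O)O | starting material
2 | (S)-4-benzyloxazolidin-2-one | O=C1N[C@@H](Cc2ccccc2)CO1 | starting material
3 | 3,3-dimethylpent-4-enoic pivalic anhydride | C=CC(C)(C)CC(=O)OC(=O)C(C)(C)C | intermediate
4 | (S)-4-benzyl-3-(3,3-dimethylpent-4-enoyl)oxazolidin-2-one | C=CC(C)(C)CC(=O)N1[C@@H](Cc2ccccc2)COC1=O | intermediate
5 | 3-bromo-2-methylprop-1-ene | C=C(C)CBr | starting material
6 | (S)-4-benzyl-3-[(2S)-3,3-dimethyl-2-(2-methylprop-2-en-1-yl)pent-4-enoyl]oxazolidin-2-one | C=CC(C)(C)[C@H](CC(C)=C)C(=O)N1[C@@H](Cc2ccccc2)COC1=O | intermediate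
7 | (2S)-3,3-dimethyl-2-(2-methylprop-2-en-1-yl)pent-4-en-1-ol | C=CC(C)(C)[C@H](CC(C)=C)CO | intermediate
8 | tert-butyl{[(2S)-3,3-dimethyl-2-(2-methylprop-2-en-1-yl)pent-4-en-1-yl]oxy}diphenylsilane | C=CC(C)(C)[C@H](CC(C)=C)CO[Si](c1ccccc1)(c1ccccc1)C(C)(C)C | intermediate
9 | (3S)-3-{[(tert-butyldiphenylsilyl)oxy]methyl}-2,2-dimethyl-5-oxohexanal | O=CC(C)(C)[C@H](CC(C)=O)CO[Si](c1ccccc1)(c1ccccc1)C(C)(C)C | intermediate
10 | (5S)-5-{[(tert-butyldiphenylsilyl)oxy]methyl}-3-hydroxy-4,4-dimethylcyclohexan-1-one (both C-3 epimers) | O=C1CC(O)C(C)(C)[C@@H](CO[Si](c2ccccc2)(c2ccccc2)C(C)(C)C)C1 | intermediate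
11 | (5S)-5-{[(tert-butyldiphenylsilyl)oxy]methyl}-4,4-dimethylcyclohex-2-en-1-one | O=C1C=CC(C)(C)[C@@H](CO[Si](c2ccccc2)(c2ccccc2)C(C)(C)C)C1 | intermediate
12 | ethyl formate | CCOC=O | starting material
13 | (5R,6Z)-5-{[(tert-butyldiphenylsilyl)oxy]methyl}-6-(hydroxymethylidene)-4,4-dimethylcyclohex-2-en-1-one | O=C1C=CC(C)(C)[C@@H](CO[Si](c2ccccc2)(c2ccccc2)C(C)(C)C)/C1=C/O | intermediate
14 | methyl prop-2-enoate (methyl acrylate) | C=CC(=O)OC | starting material
15 | methyl 3-[(1S,6R)-6-{[(tert-butyldiphenylsilyl)oxy]methyl}-1-formyl-5,5-dimethyl-2-oxocyclohex-3-en-1-yl]propanoate | O=C[C@]1(CCC(=O)OC)[C@H](CO[Si](c2ccccc2)(c2ccccc2)C(C)(C)C)C(C)(C)C=CC1=O | intermediate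
16 | methyl 3-[(1S,2R)-2-{[(tert-butyldiphenylsilyl)oxy]methyl}-1-formyl-3,3-dimethyl-6-oxocyclohexyl]propanoate | O=C[C@]1(CCC(=O)OC)[C@H](CO[Si](c2ccccc2)(c2ccccc2)C(C)(C)C)C(C)(C)CCC1=O | intermediate
17 | methyl 3-[(1S,2R)-2-{[(tert-butyldiphenylsilyl)oxy]methyl}-1-(hydroxymethyl)-3,3-dimethyl-6-oxocyclohexyl]propanoate | OC[C@]1(CCC(=O)OC)[C@H](CO[Si](c2ccccc2)(c2ccccc2)C(C)(C)C)C(C)(C)CCC1=O | intermediate
18 | (6S,11R)-11-{[(tert-butyldiphenylsilyl)oxy]methyl}-10,10-dimethyl-2-oxaspiro[5.5]undecane-3,7-dione | O=C1CC[C@@]2(CO1)[C@H](CO[Si](c3ccccc3)(c3ccccc3)C(C)(C)C)C(C)(C)CCC2=O | intermediate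
19 | (6S,11R)-11-{[(tert-butyldiphenylsilyl)oxy]methyl}-10,10-dimethyl-4-(phenylselanyl)-2-oxaspiro[5.5]undecane-3,7-dione (both C-4 epimers) | O=C1C([Se]c4ccccc4)C[C@@]2(CO1)[C@H](CO[Si](c3ccccc3)(c3ccccc3)C(C)(C)C)C(C)(C)CCC2=O | intermediate
20 | (6S,11R)-11-{[(tert-butyldiphenylsilyl)oxy]methyl}-10,10-dimethyl-4-(phenylseleninyl)-2-oxaspiro[5.5]undecane-3,7-dione | O=C1C([Se](=O)c4ccccc4)C[C@@]2(CO1)[C@H](CO[Si](c3ccccc3)(c3ccccc3)C(C)(C)C)C(C)(C)CCC2=O | intermediate
21 | (6S,11R)-11-{[(tert-butyldiphenylsilyl)oxy]methyl}-10,10-dimethyl-2-oxaspiro[5.5]undec-4-ene-3,7-dione | O=C1C=C[C@@]2(CO1)[C@H](CO[Si](c3ccccc3)(c3ccccc3)C(C)(C)C)C(C)(C)CCC2=O | intermediate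
22 | 3-acetyloxolan-2-one (2-acetylbutyrolactone, racemic) | CC(=O)C1CCOC1=O | starting material
23 | 3-(2-methyl-1,3-dioxolan-2-yl)oxolan-2-one (racemic) | CC1(OCCO1)C2CCOC2=O | intermediate
24 | 2-(2-methyl-1,3-dioxolan-2-yl)butane-1,4-diol (racemic) | CC1(OCCO1)C(CO)CCO | intermediate
25 | 4-hydroxy-3-(2-methyl-1,3-dioxolan-2-yl)butyl 4-methylbenzenesulfonate (racemic) | CC1(OCCO1)C(CO)CCOS(=O)(=O)c2ccc(C)cc2 | intermediate
26 | 4-[(tert-butyldimethylsilyl)oxy]-3-(2-methyl-1,3-dioxolan-2-yl)butyl 4-methylbenzenesulfonate (racemic) | CC1(OCCO1)C(CO[Si](C)(C)C(C)(C)C)CCOS(=O)(=O)c2ccc(C)cc2 | intermediate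
27 | tert-butyl[4-iodo-2-(2-methyl-1,3-dioxolan-2-yl)butoxy]dimethylsilane (racemic) | CC1(OCCO1)C(CO[Si](C)(C)C(C)(C)C)CCI | intermediate
28 | {4-[(tert-butyldimethylsilyl)oxy]-3-(2-methyl-1,3-dioxolan-2-yl)butyl}magnesium iodide | CC1(OCCO1)C(CO[Si](C)(C)C(C)(C)C)CC[Mg]I | intermediate
29 | (5R,6S,11R)-5-{4-[(tert-butyldimethylsilyl)oxy]-3-(2-methyl-1,3-dioxolan-2-yl)butyl}-11-{[(tert-butyldiphenylsilyl)oxy]methyl}-10,10-dimethyl-3-[(trimethylsilyl)oxy]-2-oxaspiro[5.5]undec-3-en-7-one (side-chain epimers) | C[Si](C)(C)OC1=C[C@@H](CCC(CO[Si](C)(C)C(C)(C)C)C2(C)OCCO2)[C@@]3(CO1)[C@H](CO[Si](c4ccccc4)(c4ccccc4)C(C)(C)C)C(C)(C)CCC3=O | intermediate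
30 | (5R,6S,11R)-5-{4-[(tert-butyldimethylsilyl)oxy]-3-(2-methyl-1,3-dioxolan-2-yl)butyl}-11-{[(tert-butyldiphenylsilyl)oxy]methyl}-10,10-dimethyl-2-oxaspiro[5.5]undecane-3,7-dione (side-chain epimers) | O=C1C[C@@H](CCC(CO[Si](C)(C)C(C)(C)C)C2(C)OCCO2)[C@@]3(CO1)[C@H](CO[Si](c4ccccc4)(c4ccccc4)C(C)(C)C)C(C)(C)CCC3=O | intermediate
31 | (5R,6S,11R)-11-{[(tert-butyldiphenylsilyl)oxy]methyl}-5-[4-hydroxy-3-(2-methyl-1,3-dioxolan-2-yl)butyl]-10,10-dimethyl-2-oxaspiro[5.5]undecane-3,7-dione (side-chain epimers) | O=C1C[C@@H](CCC(CO)C2(C)OCCO2)[C@@]3(CO1)[C@H](CO[Si](c4ccccc4)(c4ccccc4)C(C)(C)C)C(C)(C)CCC3=O | intermediate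
32 | (5R,6S,11R)-11-{[(tert-butyldiphenylsilyl)oxy]methyl}-5-[4-iodo-3-(2-methyl-1,3-dioxolan-2-yl)butyl]-10,10-dimethyl-2-oxaspiro[5.5]undecane-3,7-dione (side-chain epimers) | O=C1C[C@@H](CCC(CI)C2(C)OCCO2)[C@@]3(CO1)[C@H](CO[Si](c4ccccc4)(c4ccccc4)C(C)(C)C)C(C)(C)CCC3=O | intermediate
33 | (5R,6S,11R)-7-[(tert-butyldimethylsilyl)oxy]-11-{[(tert-butyldiphenylsilyl)oxy]methyl}-5-[4-iodo-3-(2-methyl-1,3-dioxolan-2-yl)butyl]-10,10-dimethyl-2-oxaspiro[5.5]undec-7-en-3-one (side-chain epimers) | O=C1C[C@@H](CCC(CI)C2(C)OCCO2)[C@@]3(CO1)[C@H](CO[Si](c4ccccc4)(c4ccccc4)C(C)(C)C)C(C)(C)CC=C3O[Si](C)(C)C(C)(C)C | intermediate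
34 | (1S,6R,4a'R,8a'S)-2-[(tert-butyldimethylsilyl)oxy]-6-{[(tert-butyldiphenylsilyl)oxy]methyl}-5,5-dimethyl-7'-(2-methyl-1,3-dioxolan-2-yl)perhydrospiro[cyclohex-2-ene-1,4'-isochroman]-1'-one (cis-fused; C-7' epimers) | CC1(OCCO1)C2CC[C@@H]3[C@H](C2)C(=O)OC[C@]34C(O[Si](C)(C)C(C)(C)C)=CCC(C)(C)[C@H]4CO[Si](c5ccccc5)(c5ccccc5)C(C)(C)C | intermediate
35 | (1S,6R,4a'R,8a'S)-6-{[(tert-butyldiphenylsilyl)oxy]methyl}-5,5-dimethyl-7'-(2-methyl-1,3-dioxolan-2-yl)perhydrospiro[cyclohex-3-ene-1,4'-isochromane]-1',2-dione (C-7' epimers) | CC1(OCCO1)C2CC[C@@H]3[C@H](C2)C(=O)OC[C@]34C(=O)C=CC(C)(C)[C@H]4CO[Si](c5ccccc5)(c5ccccc5)C(C)(C)C | intermediate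
36 | (1S,6R,4a'R,8a'S)-7'-acetyl-6-{[(tert-butyldiphenylsilyl)oxy]methyl}-5,5-dimethylperhydrospiro[cyclohex-3-ene-1,4'-isochromane]-1',2-dione (C-7' epimers) | CC(=O)C1CC[C@@H]2[C@H](C1)C(=O)OC[C@]23C(=O)C=CC(C)(C)[C@H]3CO[Si](c4ccccc4)(c4ccccc4)C(C)(C)C | intermediate
37 | (1S,6R,4a'R,7'R,8a'S)-7'-acetyl-6-{[(tert-butyldiphenylsilyl)oxy]methyl}-5,5-dimethylperhydrospiro[cyclohex-3-ene-1,4'-isochromane]-1',2-dione | CC(=O)[C@@H]1CC[C@@H]2[C@H](C1)C(=O)OC[C@]23C(=O)C=CC(C)(C)[C@H]3CO[Si](c4ccccc4)(c4ccccc4)C(C)(C)C | intermediate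
38 | 1-[(1S,6R,4a'R,7'R,8a'S)-6-{[(tert-butyldiphenylsilyl)oxy]methyl}-5,5-dimethyl-1',2-dioxoperhydrospiro[cyclohex-3-ene-1,4'-isochroman]-7'-yl]ethenyl trifluoromethanesulfonate | C=C(OS(=O)(=O)C(F)(F)F)[C@@H]1CC[C@@H]2[C@H](C1)C(=O)OC[C@]23C(=O)C=CC(C)(C)[C@H]3CO[Si](c4ccccc4)(c4ccccc4)C(C)(C)C | intermediate
39 | 2-(trimethylsilyl)ethyl 2-[(1S,6R,4a'R,7'R,8a'S)-6-{[(tert-butyldiphenylsilyl)oxy]methyl}-5,5-dimethyl-1',2-dioxoperhydrospiro[cyclohex-3-ene-1,4'-isochroman]-7'-yl]prop-2-enoate | C=C(C(=O)OCC[Si](C)(C)C)[C@@H]1CC[C@@H]2[C@H](C1)C(=O)OC[C@]23C(=O)C=CC(C)(C)[C@H]3CO[Si](c4ccccc4)(c4ccccc4)C(C)(C)C | intermediate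
40 | 2-[(1S,6R,4a'R,7'R,8a'S)-6-(hydroxymethyl)-5,5-dimethyl-1',2-dioxoperhydrospiro[cyclohex-3-ene-1,4'-isochroman]-7'-yl]prop-2-enoic acid | C=C(C(=O)O)[C@@H]1CC[C@@H]2[C@H](C1)C(=O)OC[C@]23C(=O)C=CC(C)(C)[C@H]3CO | intermediate
41 | 2-[(1R,2S,5R,4a'R,7'R,8a'S)-8,8-dimethyl-1',3-dioxoperhydrospiro[6-oxabicyclo[3.2.1]octane-2,4'-isochroman]-7'-yl]prop-2-enoic acid (CNP0268721.2) | C=C(C(=O)O)[C@@H]1CC[C@@H]2[C@H](C1)C(=O)OC[C@]21C(=O)C[C@H]2OC[C@@H]1C2(C)C | target

**Summary**
Total step count: 28. Longest linear sequence: 23 steps (steps 1–12, then 18–28); the side branch is steps 13–17.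

Three steps most likely to fail:

Step 8 (key Michael addition). The formyl group can be lost by retro-Claisen cleavage under base, and the hindered donor may add slowly to the acrylate. The fallback sets out from 13. Et3N-mediated addition to the much more reactive acrolein gives the enone dialdehyde F1. Hydrogenation (H2, Pd/C) gives the saturated keto dialdehyde F2, and NaBH4 at −78 °C reduces both aldehydes to the keto diol F3. TEMPO/PhI(OAc)2 then oxidises the unhindered primary alcohol and carries the resulting lactol F4 on to the lactone, so the route is rejoined at 18.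

Step 11 (selenenylation of the dienolate). The ketone enolate may compete, giving selenenylation next to the ketone, double selenenylation or Claisen-type attack on the lactone. The fallback sets out from 18. TBSOTf/Et3N masks the ketone as the silyl enol ether F5, so that only one enolate is needed. LDA (1.1 equiv) and methyl benzenesulfinate give the α-sulfinyl lactone F6, and thermolysis (PhMe, 110 °C, CaCO3) gives the unsaturated lactone silyl enol ether F7. Dilute HCl in THF hydrolyses the enol ether, and the route is rejoined at 21.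

Step 18 (copper-catalysed 1,4-addition). The β-carbon sits next to a quaternary centre, and the Grignard reagent may attack the ketone instead. The fallback sets out from 21 and 27 and replaces the organometallic by a radical (Giese) conjugate addition: (Me3Si)3SiH, AIBN, PhMe, 80 °C, slow addition of the silane. The primary radical from 27 adds to the same face of 21 and hydrogen transfer gives 30 directly, where the route is rejoined; this fallback makes no new compound (F0).

**Further compounds**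
F1 | step 8 | (1S,6R)-6-{[(tert-butyldiphenylsilyl)oxy]methyl}-5,5-dimethyl-2-oxo-1-(3-oxopropyl)cyclohex-3-ene-1-carbaldehyde | O=C[C@]1(CCC=O)[C@H](CO[Si](c2ccccc2)(c2ccccc2)C(C)(C)C)C(C)(C)C=CC1=O
F2 | step 8 | (1S,2R)-2-{[(tert-butyldiphenylsilyl)oxy]methyl}-3,3-dimethyl-6-oxo-1-(3-oxopropyl)cyclohexane-1-carbaldehyde | O=C[C@]1(CCC=O)[C@H](CO[Si](c2ccccc2)(c2ccccc2)C(C)(C)C)C(C)(C)CCC1=O
F3 | step 8 | (2S,3R)-3-{[(tert-butyldiphenylsilyl)oxy]methyl}-2-(hydroxymethyl)-2-(3-hydroxypropyl)-4,4-dimethylcyclohexan-1-one | OC[C@]1(CCCO)[C@H](CO[Si](c2ccccc2)(c2ccccc2)C(C)(C)C)C(C)(C)CCC1=O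
F4 | step 8 | (6S,11R)-11-{[(tert-butyldiphenylsilyl)oxy]methyl}-3-hydroxy-10,10-dimethyl-2-oxaspiro[5.5]undecan-7-one (both anomers) | OC1CC[C@@]2(CO1)[C@H](CO[Si](c3ccccc3)(c3ccccc3)C(C)(C)C)C(C)(C)CCC2=O
F5 | step 11 | (6S,11R)-7-[(tert-butyldimethylsilyl)oxy]-11-{[(tert-butyldiphenylsilyl)oxy]methyl}-10,10-dimethyl-2-oxaspiro[5.5]undec-7-en-3-one | O=C1CC[C@@]2(CO1)[C@H](CO[Si](c3ccccc3)(c3ccccc3)C(C)(C)C)C(C)(C)CC=C2O[Si](C)(C)C(C)(C)C
F6 | step 11 | (6S,11R)-7-[(tert-butyldimethylsilyl)oxy]-11-{[(tert-butyldiphenylsilyl)oxy]methyl}-10,10-dimethyl-4-(phenylsulfinyl)-2-oxaspiro[5.5]undec-7-en-3-one (mixture at C-4 and sulfur) | O=C1C(S(=O)c4ccccc4)C[C@@]2(CO1)[C@H](CO[Si](c3ccccc3)(c3ccccc3)C(C)(C)C)C(C)(C)CC=C2O[Si](C)(C)C(C)(C)C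
F7 | step 11 | (6S,11R)-7-[(tert-butyldimethylsilyl)oxy]-11-{[(tert-butyldiphenylsilyl)oxy]methyl}-10,10-dimethyl-2-oxaspiro[5.5]undeca-4,7-dien-3-one | O=C1C=C[C@@]2(CO1)[C@H](CO[Si](c3ccccc3)(c3ccccc3)C(C)(C)C)C(C)(C)CC=C2O[Si](C)(C)C(C)(C)C
F0 | step 18 | none | none
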